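**Retrosynthetic overview**
- The route rests on the array C15(OH)–C10(spiro)–C16(O). With C16 as a ketone, ring A (C7–C8–C9–C10–C16) and ring B (C10–C11–C12–C13–C14–C15, C15 a methyl carbinol) form a β‑hydroxy cyclopentanone. This is the retron of a 2,3‑epoxy alcohol in which C16 is a cyclobutanol carbon and C10–C15 is an epoxide.
- Ring B comes first, from an anisole by Birch reduction (C12 masked as ketal, tetrasubstituted C10=C15 alkene carrying the cyclobutanol). Enantioselective epoxidation follows, and ring A is then closed by four‑to‑five ring expansion, which creates spiro C10.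
- On the spiro ketone: the C7 handle is set by aldol addition, C16–OH by O15‑directed reduction, the C11 chain by α′‑aldol, dehydration and hydrogenation on the C13=C14 enone, and C12 is converted to the dibromoalkene.
- Side chain: the C17=C18 geometry is locked in a butenolide, and C19=C20 is made by Horner–Wadsworth–Emmons olefination of the lactol. The enal is finished by two palladium couplings on C12=CBr2 and desilylation.

Key step: step 5

Remark on locants: ring A = C7, C8, C9, C10, C16; ring B = C10 to C15; C17 is the side‑chain carbon on C7, C17′ its CH2O carbon, C18 to C21 the diene carbons; C1′ to C3′ the propyl chain on C11. These are route locants, not IUPAC locants.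
Remark on step 4: the ligand antipode is chosen to give the (10S,15S) epoxide; the sense of induction on this tetrasubstituted alkene is to be established on the first run.
Remark on mixtures: C17 (compounds 12 to 26), C11/C1′ (21, 22), the C11=C1′ geometry (23) and the lactol carbon (31) are inconsequential mixtures.

Step 1
Reactants: 1 2-bromo-4-methoxy-1-methylbenzene; 2 cyclobutanone
Product: 4 1-(5-methoxy-2-methylphenyl)cyclobutan-1-ol, via aryllithium 3 (not isolated)
Conditions: n-BuLi, THF, −78 °C; then 2, −78 to 0 °C; H2O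
Reagents that add atoms: none
Why: Bromine–lithium exchange gives the aryllithium, which adds to the strained and therefore electrophilic ketone (organolithium 1,2-addition).

Step 2
Reactants: 4 1-(5-methoxy-2-methylphenyl)cyclobutan-1-ol
Product: 5 1-(5-methoxy-2-methylcyclohexa-1,4-dien-1-yl)cyclobutan-1-ol
Conditions: Li, NH3(l), t-BuOH, THF, −78 °C; then MeOH
Reagents that add atoms: none
Why: Birch reduction protonates the two unsubstituted carbons ortho and meta to OMe (C11 and C14), so the methoxy-bearing carbon and both alkyl-bearing carbons stay olefinic and the C10=C15 alkene is placed regiospecifically, while the benzylic alcohol is carried as its lithium alkoxide and resists C–O cleavage.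

Step 3
Reactants: 5 1-(5-methoxy-2-methylcyclohexa-1,4-dien-1-yl)cyclobutan-1-ol
Product: 6 1-(8-methyl-1,4-dioxaspiro[4.5]dec-7-en-7-yl)cyclobutan-1-ol
Conditions: HOCH2CH2OH, PPTS, CH2Cl2, rt
Reagents that add atoms: ethylene glycol, OCCO
Why: Acid-catalysed addition of the diol to the enol ether (transketalisation) traps the C12 oxocarbenium ion as the dioxolane without moving the C10=C15 bond, the weak acid being unable to protonate the tetrasubstituted alkene or ionise the cyclobutanol.

Step 4
Reactants: 6 1-(8-methyl-1,4-dioxaspiro[4.5]dec-7-en-7-yl)cyclobutan-1-ol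
Product: 7 epoxy cyclobutanol 1-[(1S,6S)-6-methylspiro[7-oxabicyclo[4.1.0]heptane-3,2'-[1,3]dioxolan]-1-yl]cyclobutan-1-ol
Conditions: Hf(OtBu)4 (10 mol%), trans-N,N′-(cyclohexane-1,2-diyl)bis(N-hydroxy-2,2-diphenylacetamide) (12 mol%, the antipode that gives 7), PhC(CH3)2OOH, toluene, 0 °C
Reagents that add atoms: cumene hydroperoxide, CC(C)(OO)c1ccccc1
Why: The hafnium bishydroxamate binds the tertiary allylic alkoxide and the hydroperoxide together and delivers oxygen to one enantiotopic face of the alkene (hydroxyl-directed asymmetric epoxidation of a tertiary allylic alcohol), which sets C10 and C15 in one event.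

Step 5
Reactants: 7 epoxy cyclobutanol (10S,15S)
Product: 8 spiro hydroxy ketone (10R,15S): ring A cyclopentanone with C16=O; ring B with C12 ethylene ketal and C15 methyl carbinol
Conditions: BF3·OEt2 (0.3 equiv), CH2Cl2, −78 °C; then Et3N
Reagents that add atoms: none
Why: BF3 coordinates the epoxide oxygen and lengthens the C10–O bond, and the cyclobutane bond C16–C9, held antiperiplanar to it, shifts to C10 while the carbinol oxygen becomes the C16 carbonyl (semipinacol rearrangement of a 2,3-epoxy alcohol). The closest known reaction type is the Lewis-acid ring expansion of 1-(epoxycycloalkyl)cyclobutanols to spirocyclic β-hydroxy cyclopentanones. Ring A is closed by ring expansion of the four-membered ring through a 1,2-alkyl shift, not by an end-to-end cyclisation, and the same event creates the spiro junction. C10 is formed with inversion because the migrating carbon can only arrive anti to the departing oxygen, so its configuration follows from the epoxide face set in step 4, and C15 keeps its C–O bond, which leaves O15 cis to C16 on ring B. The step needs opening at C10 and not at C15: both are tertiary, but only cleavage at C10 is assisted by the strain-releasing shift and the developing carbonyl, and the low temperature and substoichiometric acid protect the ketal and suppress shifts from a C15 cation.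

Step 6
Reactants: 8 spiro hydroxy ketone
Product: 9 O15-trimethylsilyl ether of 8
Conditions: 1-(trimethylsilyl)imidazole, CH2Cl2, rt
Reagents that add atoms: 1-(trimethylsilyl)imidazole, C[Si](C)(C)n1ccnc1
Why: The N-silylimidazole silylates the hindered tertiary alcohol under neutral conditions (silyl ether formation), which blocks retro-aldol cleavage of the β-hydroxy ketone and enlarges the C15 face of ring A for step 7.

Step 7
Reactants: 9 O15-trimethylsilyl ether of 8; 10 (tert-butyldimethylsilyloxy)acetaldehyde
Product: 12 aldol adduct with a 1-hydroxy-2-(tert-butyldimethylsilyloxy)ethyl group on C7 trans to C15 across ring A, via lithium enolate 11 (not isolated)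
Conditions: LiN(iPr)2, THF, −78 °C; then 10; AcOH, −78 °C
Reagents that add atoms: none
Why: Deprotonation is possible only at C7 and the lithium enolate adds to the aldehyde (aldol addition) from the face of ring A opposite to C15 with its methyl and silyloxy groups, which sets C7.

Step 8
Reactants: 12 aldol adduct
Product: 13 triol ketone with a 1,2-dihydroxyethyl group on C7 and free O15–H
Conditions: HF·pyridine, pyridine, THF, 0 °C to rt
Reagents that add atoms: none
Why: Buffered fluoride desilylation removes the trimethylsilyl and primary tert-butyldimethylsilyl ethers without base, so neither retro-aldol cleavage nor epimerisation at C7 is expected and the dioxolane survives.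

Step 9
Reactants: 13 triol ketone
Product: 14 acetonide ketone with a 2,2-dimethyl-1,3-dioxolan-4-yl group on C7
Conditions: Me2C(OMe)2, PPTS, CH2Cl2, rt
Reagents that add atoms: 2,2-dimethoxypropane, COC(C)(C)OC
Why: Acid-catalysed acetal exchange closes the five-membered isopropylidene acetal on the 1,2-diol only (acetonide protection), which masks O17 and leaves the tertiary O15–H free as the directing group.

Step 10
Reactants: 14 acetonide ketone
Product: 15 diol with C16–OH trans to C15 across ring A and cis to the C7 substituent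
Conditions: Me4NBH(OAc)3, MeCN/AcOH, −30 °C
Reagents that add atoms: none
Why: Ligand exchange places the borohydride on O15 and hydride is delivered intramolecularly to C16 from the C15 face of ring A through a six-membered chair (Evans–Saksena directed reduction), so the new hydroxyl appears on the opposite face, cis to the C7 substituent.

Step 11
Reactants: 15 diol
Product: 16 bis(tert-butyldimethylsilyl) ether of 15 at O15 and O16
Conditions: TBSOTf, 2,6-lutidine, CH2Cl2, 0 °C to rt
Reagents that add atoms: tert-butyldimethylsilyl trifluoromethanesulfonate, CC(C)(C)[Si](C)(C)OS(=O)(=O)C(F)(F)F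
Why: The silyl triflate silylates both the hindered secondary and the tertiary alcohol (silyl ether formation), and the large O16 silyl group later shields one face of C11.

Step 12
Reactants: 16 bis-silyl ether
Product: 17 C12 ketone
Conditions: PPTS, acetone, 50 °C
Reagents that add atoms: none
Why: Transketalisation to the solvent frees the C12 ketone, while the large excess of acetone keeps the side-chain isopropylidene acetal closed and the silyl ethers tolerate the weak acid.

Step 13
Reactants: 17 C12 ketone
Product: 18 C13=C14 enone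
Conditions: IBX, DMSO/PhF, 70 °C
Reagents that add atoms: none
Why: IBX dehydrogenates the ketone through its enol, and only C13–C14 can become the double bond because the β-position on the C11 side is the quaternary C10, so the enone blocks C13 against enolisation in step 14.

Step 14
Reactants: 18 C13=C14 enone; 19 3-(tert-butyldiphenylsilyloxy)propanal
Product: 21 α′-aldol adduct with a 1-hydroxy-3-(tert-butyldiphenylsilyloxy)propyl group on C11, via lithium enolate 20 (not isolated)
Conditions: LiN(iPr)2, THF, −78 °C; then 19; AcOH, −78 °C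
Reagents that add atoms: none
Why: The only acidic hydrogens of this γ,γ-disubstituted enone are at C11, so the cross-conjugated α′-enolate forms regiospecifically and adds to the aldehyde (aldol addition), the new centres being erased in step 15.

Step 15
Reactants: 21 α′-aldol adduct
Product: 23 cross-conjugated dienone with a C11=C1′ 3-(tert-butyldiphenylsilyloxy)propylidene group, via mesylate 22 (not isolated)
Conditions: MsCl, Et3N, CH2Cl2, 0 °C; then DBU, rt
Reagents that add atoms: none
Why: Mesylation of the secondary aldol hydroxyl and E1cB elimination with the amidine base complete the aldol condensation.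

Step 16
Reactants: 23 cross-conjugated dienone
Product: 24 saturated C12 ketone with the 3-(tert-butyldiphenylsilyloxy)propyl chain on C11 cis to C16 on ring B
Conditions: H2 (1 atm), 10% Pd/C, EtOAc, rt
Reagents that add atoms: none
Why: Heterogeneous hydrogenation saturates both enone double bonds, and hydrogen should reach C11 from the ring B face that carries C9 and the C15 methyl, because the other face is covered by the silyloxy groups on C16 and C15, so the chain ends up cis to C16 (substrate-controlled catalytic hydrogenation).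

Step 17
Reactants: 24 saturated C12 ketone
Product: 25 dibromoalkene with C12=CBr2
Conditions: CBr4, PPh3, Zn, CH2Cl2, rt; then 24, 40 °C
Reagents that add atoms: carbon tetrabromide, BrC(Br)(Br)Br
Why: The preformed ylide Ph3P=CBr2 olefinates the ketone (Corey–Fuchs/Ramirez dibromomethylenation) under non-basic conditions that should not epimerise C11, and zinc removes the bromine that would otherwise attack the silyl ethers.

Step 18
Reactants: 25 dibromoalkene
Product: 26 diol with a 1,2-dihydroxyethyl group on C7
Conditions: PPTS, MeOH, rt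
Reagents that add atoms: none
Why: Acid-catalysed methanolysis removes the terminal isopropylidene acetal, the secondary and tertiary tert-butyldimethylsilyl ethers and the primary tert-butyldiphenylsilyl ether being stable to this weak acid.

Step 19
Reactants: 26 diol
Product: 27 hydroxy ketone with a hydroxyacetyl group on C7
Conditions: [(2,9-dimethyl-1,10-phenanthroline)Pd(OAc)]2(OTf)2 (5 mol%), benzoquinone, MeCN/H2O, rt
Reagents that add atoms: none
Why: The cationic palladium acetate complex chelates the vicinal diol and oxidises its secondary hydroxyl chemoselectively with benzoquinone as terminal oxidant (palladium-catalysed diol oxidation), and divalent palladium does not insert into the C–Br bonds.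

Step 20
Reactants: 27 hydroxy ketone; 28 (triphenylphosphoranylidene)ketene
Product: 30 butenolide with a 5-oxo-2,5-dihydrofuran-3-yl group on C7, via phosphorane ester 29 (not isolated)
Conditions: toluene, 80 °C
Reagents that add atoms: none
Why: The primary hydroxyl adds to the ketene ylide and the resulting ester-stabilised phosphorane closes onto the neighbouring ketone (Bestmann butenolide synthesis by intramolecular Wittig reaction), so C19 is forced cis to the C17′ oxygen across the new C17=C18 bond.

Step 21
Reactants: 30 butenolide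
Product: 31 lactol with a 5-hydroxy-2,5-dihydrofuran-3-yl group on C7
Conditions: iBu2AlH, CH2Cl2, −78 °C; aq. KNaC4H4O6
Reagents that add atoms: none
Why: At −78 °C the hydride adds once to the lactone and the aluminium hemiacetal is stable until work-up (partial reduction of a lactone), while vinylic bromides and silyl ethers are inert.

Step 22
Reactants: 32 2-methylprop-2-en-1-ol; 33 1-bromo-3-methylbut-2-ene
Product: 35 6-methyl-2-methylidenehept-5-en-1-ol, via dilithio alkoxide 34 (not isolated)
Conditions: n-BuLi (2.2 equiv), TMEDA, Et2O/hexane, 0 °C to rt; then 33, −78 °C to rt; H2O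
Reagents that add atoms: none
Why: Double deprotonation gives the allylic dianion, whose carbanion terminus is alkylated by the primary allylic bromide at its unsubstituted carbon (dianion alkylation).

Step 23
Reactants: 35 6-methyl-2-methylidenehept-5-en-1-ol
Product: 36 2-(bromomethyl)-6-methylhepta-1,5-diene
Conditions: PBr3, Et2O, 0 °C
Reagents that add atoms: phosphorus tribromide, BrP(Br)Br
Why: The primary allylic alcohol is brominated through its phosphite ester, and allylic transposition would give the same compound because both allyl termini are CH2.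

Step 24
Reactants: 36 2-(bromomethyl)-6-methylhepta-1,5-diene
Product: 37 diethyl (6-methyl-2-methylidenehept-5-en-1-yl)phosphonate
Conditions: P(OEt)3, 130 °C, neat
Reagents that add atoms: triethyl phosphite, CCOP(OCC)OCC
Why: Michaelis–Arbuzov reaction of the allylic bromide gives the phosphonate as the volatile bromoethane distils off.

Step 25
Reactants: 31 lactol; 37 diethyl (6-methyl-2-methylidenehept-5-en-1-yl)phosphonate
Product: 39 triene dibromide with the (2Z,4E)-1-hydroxy-10-methyl-6-methylideneundeca-2,4,9-trien-2-yl chain on C7, via lithiated phosphonate 38 (not isolated)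
Conditions: LiN(iPr)2 (3 equiv), 37 (3 equiv), THF, −78 °C; then 31, −78 °C to rt; H2O
Reagents that add atoms: none
Why: The phosphonate anion opens the lactol to the γ-oxido enal and olefinates it at its α-carbon (Horner–Wadsworth–Emmons reaction), elimination from the equilibrating adduct favouring the E C19=C20 bond while the C17=C18 geometry is retained from the ring.

Step 26
Reactants: 39 triene dibromide
Product: 40 bromo Weinreb amide with C12=C(Br)C(O)N(OMe)Me; amide carbon cis to C13
Conditions: Pd(PPh3)4 (10 mol%), CO (1 atm), MeNH(OMe)·HCl, Et3N, toluene, 60 °C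
Reagents that add atoms: carbon monoxide, [C-]#[O+]; N,O-dimethylhydroxylamine hydrochloride, CNOC.Cl
Why: Zerovalent palladium should insert first into the C–Br bond on the C13 side, which is not flanked by the substituted C11, and the acylpalladium formed with CO is captured by the hydroxylamine (site-selective aminocarbonylation of a 1,1-dibromoalkene), so the carbonyl carbon is placed cis to C13.

Step 27
Reactants: 40 bromo Weinreb amide
Product: 41 methyl Weinreb amide with C12=C(CH3)C(O)N(OMe)Me; methyl cis to C11
Conditions: MeZnCl, Pd(PPh3)4 (10 mol%), THF, 50 °C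
Reagents that add atoms: methylzinc chloride, C[Zn]Cl
Why: Negishi coupling of the remaining amide-activated C–Br bond proceeds with retention of alkene geometry, the free hydroxyl only consuming one equivalent of the zinc reagent.

Step 28
Reactants: 41 methyl Weinreb amide
Product: 42 tris-silyl ether of the target: O15 and O16 tert-butyldimethylsilyl; O3′ tert-butyldiphenylsilyl
Conditions: iBu2AlH, THF, −78 to −40 °C; aq. KNaC4H4O6
Reagents that add atoms: none
Why: The hydride reduces the N-methoxy-N-methylamide to a chelated tetrahedral intermediate that releases the aldehyde only on work-up (Weinreb amide reduction), so the enal is not reduced further.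

Step 29
Reactants: 42 tris-silyl ether of the target
Product: 43 target CNP0246965.2 (7S,10S,11R,15S,16R)
Conditions: HF·pyridine, pyridine, THF, 0 °C to rt
Reagents that add atoms: none
Why: Buffered HF·pyridine cleaves the three silyl ethers (fluoride desilylation) under conditions too mild to isomerise the tetrasubstituted enal or the triene.

**Compound list**
1 | 2-bromo-4-methoxy-1-methylbenzene | COc1ccc(C)c(Br)c1 | starting material
2 | cyclobutanone | O=C1CCC1 | starting material
3 | (5-methoxy-2-methylphenyl)lithium (not isolated) | COc1ccc(C)c([Li])c1 | intermediate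
4 | 1-(5-methoxy-2-methylphenyl)cyclobutan-1-ol | COc1ccc(C)c(c1)C2(O)CCC2 | intermediate
5 | 1-(5-methoxy-2-methylcyclohexa-1,4-dien-1-yl)cyclobutan-1-ol | COC1=CCC(C)=C(C1)C2(O)CCC2 | intermediate
6 | 1-(8-methyl-1,4-dioxaspiro[4.5]dec-7-en-7-yl)cyclobutan-1-ol | OC1(CCC1)C2=C(C)CCC3(C2)OCCO3 | intermediate
7 | epoxy cyclobutanol, 1-[(1S,6S)-6-methylspiro[7-oxabicyclo[4.1.0]heptane-3,2'-[1,3]dioxolan]-1-yl]cyclobutan-1-ol (10S,15S) | OC1(CCC1)[C@@]23CC4(OCCO4)CC[C@]2(C)O3 | intermediate
8 | spiro hydroxy ketone (10R,15S): C16 ketone, C12 ethylene ketal, C15 methyl carbinol, O15 cis to C16 | C1CC[C@]2(CC3(OCCO3)CC[C@]2(C)O)C1=O | intermediate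
9 | O15-trimethylsilyl ether of 8 | C1CC[C@]2(CC3(OCCO3)CC[C@]2(C)O[Si](C)(C)C)C1=O | intermediate
10 | (tert-butyldimethylsilyloxy)acetaldehyde | O=CCO[Si](C)(C)C(C)(C)C | starting material
11 | lithium C16(O)=C7 enolate of 9 (not isolated) | C1C[C@]2(CC3(OCCO3)CC[C@]2(C)O[Si](C)(C)C)C(O[Li])=C1 | intermediate
12 | aldol adduct: 9 with 1-hydroxy-2-(tert-butyldimethylsilyloxy)ethyl on C7, trans to C15 across ring A | OC(CO[Si](C)(C)C(C)(C)C)[C@@H]1CC[C@]2(CC3(OCCO3)CC[C@]2(C)O[Si](C)(C)C)C1=O | intermediate
13 | triol ketone: 8 with 1,2-dihydroxyethyl on C7 | OCC(O)[C@@H]1CC[C@]2(CC3(OCCO3)CC[C@]2(C)O)C1=O | intermediate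
14 | acetonide ketone: 8 with 2,2-dimethyl-1,3-dioxolan-4-yl on C7 | CC1(C)OCC(O1)[C@@H]2CC[C@]3(CC4(OCCO4)CC[C@]3(C)O)C2=O | intermediate
15 | diol: 14 reduced at C16, O16 cis to the C7 substituent and trans to C15 | CC1(C)OCC(O1)[C@@H]2CC[C@]3(CC4(OCCO4)CC[C@]3(C)O)[C@@H]2O | intermediate
16 | O15,O16-bis(tert-butyldimethylsilyl) ether of 15 | CC1(C)OCC(O1)[C@@H]2CC[C@]3(CC4(OCCO4)CC[C@]3(C)O[Si](C)(C)C(C)(C)C)[C@@H]2O[Si](C)(C)C(C)(C)C | intermediate
17 | C12 ketone from 16 | CC1(C)OCC(O1)[C@@H]2CC[C@]3(CC(=O)CC[C@]3(C)O[Si](C)(C)C(C)(C)C)[C@@H]2O[Si](C)(C)C(C)(C)C | intermediate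
18 | C13=C14 enone of 17 | CC1(C)OCC(O1)[C@@H]2CC[C@]3(CC(=O)C=C[C@]3(C)O[Si](C)(C)C(C)(C)C)[C@@H]2O[Si](C)(C)C(C)(C)C | intermediate
19 | 3-(tert-butyldiphenylsilyloxy)propanal | O=CCCO[Si](c1ccccc1)(c1ccccc1)C(C)(C)C | starting material
20 | lithium C11=C12(O) enolate of 18 (not isolated) | CC1(C)OCC(O1)[C@@H]2CC[C@]3(C=C(O[Li])C=C[C@]3(C)O[Si](C)(C)C(C)(C)C)[C@@H]2O[Si](C)(C)C(C)(C)C | intermediate
21 | α′-aldol adduct: 18 with 1-hydroxy-3-(tert-butyldiphenylsilyloxy)propyl on C11 | CC1(C)OCC(O1)[C@@H]2CC[C@]3(C(C(O)CCO[Si](c4ccccc4)(c4ccccc4)C(C)(C)C)C(=O)C=C[C@]3(C)O[Si](C)(C)C(C)(C)C)[C@@H]2O[Si](C)(C)C(C)(C)C | intermediate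
22 | C1′ methanesulfonate of 21 (not isolated) | CC1(C)OCC(O1)[C@@H]2CC[C@]3(C(C(OS(C)(=O)=O)CCO[Si](c4ccccc4)(c4ccccc4)C(C)(C)C)C(=O)C=C[C@]3(C)O[Si](C)(C)C(C)(C)C)[C@@H]2O[Si](C)(C)C(C)(C)C | intermediate
23 | cross-conjugated dienone: 18 with C11=C1′ 3-(tert-butyldiphenylsilyloxy)propylidene | CC1(C)OCC(O1)[C@@H]2CC[C@]3(C(=CCCO[Si](c4ccccc4)(c4ccccc4)C(C)(C)C)C(=O)C=C[C@]3(C)O[Si](C)(C)C(C)(C)C)[C@@H]2O[Si](C)(C)C(C)(C)C | intermediate
24 | saturated C12 ketone, 3-(tert-butyldiphenylsilyloxy)propyl on C11 cis to C16 on ring B | CC1(C)OCC(O1)[C@@H]2CC[C@]3([C@H](CCCO[Si](c4ccccc4)(c4ccccc4)C(C)(C)C)C(=O)CC[C@]3(C)O[Si](C)(C)C(C)(C)C)[C@@H]2O[Si](C)(C)C(C)(C)C | intermediate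
25 | dibromoalkene: 24 with C12=CBr2 | CC1(C)OCC(O1)[C@@H]2CC[C@]3([C@H](CCCO[Si](c4ccccc4)(c4ccccc4)C(C)(C)C)C(=C(Br)Br)CC[C@]3(C)O[Si](C)(C)C(C)(C)C)[C@@H]2O[Si](C)(C)C(C)(C)C | intermediate
26 | diol: 25 with 1,2-dihydroxyethyl on C7 | OCC(O)[C@@H]1CC[C@]2([C@H](CCCO[Si](c3ccccc3)(c3ccccc3)C(C)(C)C)C(=C(Br)Br)CC[C@]2(C)O[Si](C)(C)C(C)(C)C)[C@@H]1O[Si](C)(C)C(C)(C)C | intermediate
27 | hydroxy ketone: hydroxyacetyl on C7 | OCC(=O)[C@@H]1CC[C@]2([C@H](CCCO[Si](c3ccccc3)(c3ccccc3)C(C)(C)C)C(=C(Br)Br)CC[C@]2(C)O[Si](C)(C)C(C)(C)C)[C@@H]1O[Si](C)(C)C(C)(C)C | intermediate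
28 | (triphenylphosphoranylidene)ketene | O=C=C=P(c1ccccc1)(c1ccccc1)c1ccccc1 | starting material
29 | (triphenylphosphoranylidene)acetate ester of 27 (not isolated) | O=C(C=P(c1ccccc1)(c1ccccc1)c1ccccc1)OCC(=O)[C@@H]2CC[C@]3([C@H](CCCO[Si](c4ccccc4)(c4ccccc4)C(C)(C)C)C(=C(Br)Br)CC[C@]3(C)O[Si](C)(C)C(C)(C)C)[C@@H]2O[Si](C)(C)C(C)(C)C | intermediate
30 | butenolide: 5-oxo-2,5-dihydrofuran-3-yl on C7 | O=C1OCC(=C1)[C@@H]2CC[C@]3([C@H](CCCO[Si](c4ccccc4)(c4ccccc4)C(C)(C)C)C(=C(Br)Br)CC[C@]3(C)O[Si](C)(C)C(C)(C)C)[C@@H]2O[Si](C)(C)C(C)(C)C | intermediate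
31 | lactol: 5-hydroxy-2,5-dihydrofuran-3-yl on C7 | OC1OCC(=C1)[C@@H]2CC[C@]3([C@H](CCCO[Si](c4ccccc4)(c4ccccc4)C(C)(C)C)C(=C(Br)Br)CC[C@]3(C)O[Si](C)(C)C(C)(C)C)[C@@H]2O[Si](C)(C)C(C)(C)C | intermediate
32 | 2-methylprop-2-en-1-ol | CC(=C)CO | starting material
33 | 1-bromo-3-methylbut-2-ene | CC(C)=CCBr | starting material
34 | dilithio derivative of 32 (not isolated) | [Li]CC(=C)CO[Li] | intermediate
35 | 6-methyl-2-methylidenehept-5-en-1-ol | OCC(=C)CCC=C(C)C | intermediate
36 | 2-(bromomethyl)-6-methylhepta-1,5-diene | BrCC(=C)CCC=C(C)C | intermediate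
37 | diethyl (6-methyl-2-methylidenehept-5-en-1-yl)phosphonate | CCOP(=O)(CC(=C)CCC=C(C)C)OCC | intermediate
38 | α-lithio derivative of 37 (not isolated) | CCOP(=O)(OCC)C([Li])C(=C)CCC=C(C)C | intermediate
39 | triene dibromide: (2Z,4E)-1-hydroxy-10-methyl-6-methylideneundeca-2,4,9-trien-2-yl on C7, C12=CBr2 | C=C(/C=C/C=C(\CO)[C@@H]1CC[C@]2([C@H](CCCO[Si](c3ccccc3)(c3ccccc3)C(C)(C)C)C(=C(Br)Br)CC[C@]2(C)O[Si](C)(C)C(C)(C)C)[C@@H]1O[Si](C)(C)C(C)(C)C)CCC=C(C)C | intermediate
40 | bromo Weinreb amide: C12=C(Br)C(O)N(OMe)Me, Br cis to C11 | C=C(/C=C/C=C(\CO)[C@@H]1CC[C@]2([C@H](CCCO[Si](c3ccccc3)(c3ccccc3)C(C)(C)C)/C(=C(\Br)C(=O)N(C)OC)CC[C@]2(C)O[Si](C)(C)C(C)(C)C)[C@@H]1O[Si](C)(C)C(C)(C)C)CCC=C(C)C | intermediate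
41 | methyl Weinreb amide: C12=C(CH3)C(O)N(OMe)Me, methyl cis to C11 | C=C(/C=C/C=C(\CO)[C@@H]1CC[C@]2([C@H](CCCO[Si](c3ccccc3)(c3ccccc3)C(C)(C)C)/C(=C(\C)C(=O)N(C)OC)CC[C@]2(C)O[Si](C)(C)C(C)(C)C)[C@@H]1O[Si](C)(C)C(C)(C)C)CCC=C(C)C | intermediate
42 | tris-silyl ether of the target (O15, O16 tert-butyldimethylsilyl; O3′ tert-butyldiphenylsilyl) | C=C(/C=C/C=C(\CO)[C@@H]1CC[C@]2([C@H](CCCO[Si](c3ccccc3)(c3ccccc3)C(C)(C)C)/C(=C(\C)C=O)CC[C@]2(C)O[Si](C)(C)C(C)(C)C)[C@@H]1O[Si](C)(C)C(C)(C)C)CCC=C(C)C | intermediate
43 | CNP0246965.2 (7S,10S,11R,15S,16R; C17=C18 Z, C19=C20 E, enal E) | C=C(/C=C/C=C(\CO)[C@@H]1CC[C@]2([C@H](CCCO)/C(=C(\C)C=O)CC[C@]2(C)O)[C@@H]1O)CCC=C(C)C | target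

**Step count**
Total steps: 29. Longest linear sequence: 26 (steps 1 to 21 and 25 to 29); steps 22 to 24 make phosphonate 37.

**Steps most likely to fail**

Step 26. Oxidative addition may not discriminate well enough between the two C–Br bonds of the fully substituted dibromoalkene, or the amide-activated second C–Br bond may be carbonylated as well. The fallback replaces palladium site selection by kinetic halogen–metal exchange. It sets out from 39: n-BuLi (2.1 equiv, THF/Et2O/pentane, −105 °C) should exchange the more compressed bromine, the one cis to C11, and MeI methylates the carbenoid to give the bromo methyl alkene F1. Exchange of the remaining bromine with t-BuLi at −78 °C and formylation with DMF, with retention, comes back to the route at 42.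

Step 17. The ylide may fail to add to a ketone flanked by the substituted C11 and the quaternary C10, and forcing conditions may epimerise C11. The fallback sets out from 24: condensation with N2H4·H2O in EtOH gives the hydrazone of 24 F2. Copper-catalysed olefination of this N-unsubstituted hydrazone with CBr4 (CuCl, aq. NH3, DMSO) comes back to the route at 25.

Step 16. Hydrogen may be delivered to C11 with poor facial selectivity on the catalyst surface. The fallback sets C11 by kinetic protonation of a regiodefined enolate and sets out from 18. The α′-enolate (LiN(iPr)2) is alkylated with tert-butyl(3-iodopropoxy)diphenylsilane in THF/DMPU from the open face to give the C11 alkyl enone with the chain trans to C16 F3. Re-enolisation at C11 with KN(SiMe3)2 and protonation at −78 °C with 2,6-di-tert-butylphenol from the same open face gives the C11 epimer with the chain cis to C16 F4. Hydrogenation of C13=C14 (H2, Pd/C) comes back to the route at 24.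

Further compounds
F1 | step 26 | bromo methyl alkene: 39 with C12=C(CH3)Br, methyl cis to C11 | C=C(/C=C/C=C(\CO)[C@@H]1CC[C@]2([C@H](CCCO[Si](c3ccccc3)(c3ccccc3)C(C)(C)C)/C(=C(\C)Br)CC[C@]2(C)O[Si](C)(C)C(C)(C)C)[C@@H]1O[Si](C)(C)C(C)(C)C)CCC=C(C)C
F2 | step 17 | hydrazone of 24 | CC1(C)OCC(O1)[C@@H]2CC[C@]3([C@H](CCCO[Si](c4ccccc4)(c4ccccc4)C(C)(C)C)C(=NN)CC[C@]3(C)O[Si](C)(C)C(C)(C)C)[C@@H]2O[Si](C)(C)C(C)(C)C
F3 | step 16 | C11 alkyl enone, chain trans to C16 | CC1(C)OCC(O1)[C@@H]2CC[C@]3([C@@H](CCCO[Si](c4ccccc4)(c4ccccc4)C(C)(C)C)C(=O)C=C[C@]3(C)O[Si](C)(C)C(C)(C)C)[C@@H]2O[Si](C)(C)C(C)(C)C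
F4 | step 16 | C11 epimer of F3, chain cis to C16 | CC1(C)OCC(O1)[C@@H]2CC[C@]3([C@H](CCCO[Si](c4ccccc4)(c4ccccc4)C(C)(C)C)C(=O)C=C[C@]3(C)O[Si](C)(C)C(C)(C)C)[C@@H]2O[Si](C)(C)C(C)(C)C
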